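4.00 was the number I started from: violet's time divided by the time of the last reading, which I called the age of a flask.

the same everywhere: gas 1.4 mM (held)

| run | substrate | remark | time |
|---|---|---|---|
| Tuesday's | 10 mM | run made earlier |  |
| Monday's | 19 mM | run made earlier |  |
| violet | 10 mM |  | 120 min |
| grey | 41 mM |  | 30 min |

- Tuesday's (time / min: bis adduct / %, triple product / %): 6.00: 0.4, 0; 12.0: 4.5, 0; 20.0: 10.4, 2.3; 25.0: 9.8, 2.7; 30.0: 12.4, 4.2
- Monday's (time / min: bis adduct / %, triple product / %): 6.00: 2.0, 1.6; 12.0: 6.5, 0; 20.0: 8.8, 0; 25.0: 10.6, 2.6; 30.0: 12.2, 3.2

(standard deviation of a reading: 1 percentage point)

- at the start none of the gas is in solution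

* which one finishes higher in share of bis adduct in all that became bis adduct or triple product or isomer of the product ("neither" within 2 percentage points) (violet / grey / neither)
* share of bis adduct in all that became bis adduct or triple product or isomer of the product, violet
* share of bis adduct in all that became bis adduct or triple product or isomer of the product, grey

Monday's charge was 19 mM and Tuesday's 10 mM, with the gas held at 1.4 mM in both. Yet at the last reading their bis adduct differed by 0.2 percentage points of the charge and their triple product by 1 point, against a scatter of 1 point. So I read both runs as pseudo-first-order in substrate: at this held gas, a fraction of the charge follows the time and not the charge. That made age the reckoning: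

violet: 120 min / 30.0 min = 4.00

grey: 30 min / 30.0 min = 1.00

I expected grey to repeat the last readings, whatever its charge. Violet lay beyond every reading, and the isomer had no column, so I gave neither share a number. I put grey, the younger flask, higher, since Tuesday's triple product read 4.2% at 30.0 min against 2.3% at 20.0 min.

The forecast also chose grey and, unlike me, gave numbers: 34% for violet and 77% for grey. It read grey as I did: “Grey should therefore follow the same percentage curve”.

The flask gave grey, with 12.2% for violet and 45.9% for grey.

    gas ⇌ reagent, rate k1*(csat - [reagent]) (kL = 1.50 /s)
    reagent + single product → bis adduct (k = 0.600 /M/s)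
    substrate + reagent → single product (k = 0.290 /M/s)
    reagent + bis adduct → triple product (k = 0.260 /M/s)
    bis adduct ⇌ isomer of the product (K = 4.80, k = 0.00110 /s)

At age 1.00, grey held bis adduct 12.4% and triple product 3.97%, close to the last readings, beside isomer 10.7%. The exchange of bis adduct with its isomer has a relaxation half-life of 8.69 min in grey, shorter than violet's 120 min. At age 4.00, violet held isomer 48.1% against bis adduct 11.0%.

Grey's charge of 41 mM read at 2.0 h has age 4.00, violet's age, so the rule gives it violet's 12.2%. The computed share there is 12.3%.

The runs are calculated for substances that don't exist, noise included.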